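The bicyclo[3.3.1]nonane is cut at C2–C3 of ring B (C1–C2–C3–C4–C5–C9). The key step exploits that C2 carries a heteroatom and C3 the oxygenated aroyl carbon: a nitrile oxide raised on C1 adds to an aryl ynone on C5, carbon to C3 and oxygen to the aryl-bearing carbon. One operation thus forges C2–C3, closes ring B and fuses an isoxazole that masks the C2 carbonyl and the aroyl ketone. The precursor is a single-enantiomer ring A cyclohexanone (C1, C9, C5, C6, C7, C8) with prenyl and an (E)-aldoxime on C1, geranyl and a 3-arylpropynoyl group on C5 cis to the oxime, and geranyl on C7.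

Key step: step 16

Numbering (used for all intermediates): C1 prenyl bridgehead, C2–C3–C4 triketone bridge (aroyl on C3), C5 geranyl bridgehead, C6 CH2, C7 CH(geranyl), C8 CMe2, C9 bridging ketone. The C7 geranyl lies on the face of ring A opposite to the C2–C4 bridge.

Abbreviations: prenyl = 3-methylbut-2-en-1-yl; geranyl = (2E)-3,7-dimethylocta-2,6-dien-1-yl; TBS = tert-butyldimethylsilyl; Ar = 3,4-bis(TBS-oxy)phenyl; MOP = 2-methoxyprop-2-yl; RAMP = (R)-1-amino-2-(methoxymethyl)pyrrolidine.

Assumption: the azaenolate of hydrazone 6 is alkylated with the topicity established for RAMP hydrazones of simple cyclohexanones, which corresponds to (R) at the future C7; if the sense were opposite, SAMP would be used with no other change.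

Step 1
Reactants: 1 cyclohexane-1,3-dione; 2 prenyl bromide
Product: 3 2-prenylcyclohexane-1,3-dione
Conditions: KOH (1 equiv), H2O, 0 °C → rt
Reagents that add atoms: none
Why: C-alkylation of the dione enolate (SN2 at the primary allylic carbon) is favoured over O-alkylation in water, where the enolate oxygens are hydrogen-bonded; no stereocentre is formed.

Step 2
Reactants: 3 2-prenylcyclohexane-1,3-dione
Product: 4 3-methoxy-2-prenylcyclohex-2-en-1-one
Conditions: Me2SO4, K2CO3, acetone, reflux
Reagents that add atoms: dimethyl sulfate COS(=O)(=O)OC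
Why: O-methylation of the 2-substituted dione enolate by a hard electrophile should give the vinylogous ester without the acid that would cyclise the enol onto the prenyl alkene.

Step 3
Reactants: 4 3-methoxy-2-prenylcyclohex-2-en-1-one; 5 RAMP
Product: 6 (E)-RAMP hydrazone of 4
Conditions: p-TsOH (cat.), benzene, reflux (Dean–Stark)
Reagents that add atoms: none
Why: Hydrazone condensation at the carbonyl carbon with loss of water is the course that hydroxylamine and hydrazines take with 3-alkoxy-enones; the amino nitrogen should settle anti to the prenyl-bearing sp2 carbon to avoid allylic strain, and no new stereocentre arises.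

Step 4
Reactants: 6 (E)-RAMP hydrazone of 4; 7 geranyl bromide
Product: 8 (E)-RAMP hydrazone of (6R)-6-geranyl-3-methoxy-2-prenylcyclohex-2-en-1-one
Conditions: LiN(i-Pr)2, THF, 0 °C; then 7, −100 → −78 °C → rt
Reagents that add atoms: none
Why: Enders hydrazone alkylation: kinetic deprotonation of the CH2 next to C=N gives a lithium azaenolate chelated by the methoxymethyl arm, and geranyl bromide should attack (SN2) its unshielded face, so the auxiliary sets the (R) centre that becomes C7.

Step 5
Reactants: 8 (E)-RAMP hydrazone of (6R)-6-geranyl-3-methoxy-2-prenylcyclohex-2-en-1-one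
Product: 9 (6R)-6-geranyl-3-methoxy-2-prenylcyclohex-2-en-1-one
Conditions: sat. aq. oxalic acid, Et2O, rt (two-phase)
Reagents that add atoms: water O
Why: Mild acid hydrolysis of the hydrazone expels the protonated hydrazine into the aqueous phase, a cleavage known to spare the α-stereocentre, and the brief two-phase contact should leave the vinylogous ester intact.

Step 6
Reactants: 9 (6R)-6-geranyl-3-methoxy-2-prenylcyclohex-2-en-1-one
Product: 11 (4R)-4-geranyl-3-methyl-2-prenylcyclohex-2-en-1-one, via tertiary carbinol 10 (not isolated)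
Conditions: MeLi, CeCl3, THF, −78 °C; then 1 M HCl, 0 °C → rt
Reagents that add atoms: methyllithium [Li]C
Why: Stork–Danheiser transposition: the weakly basic organocerium reagent adds 1,2 without enolising the adjacent stereocentre, and dilute acid then expels water and methanol to give the transposed enone, in which the stereocentre is the allylic C7.

Step 7
Reactants: 11 (4R)-4-geranyl-3-methyl-2-prenylcyclohex-2-en-1-one
Product: 13 (2S,4R)-4-geranyl-2-(hydroxymethyl)-3,3-dimethyl-2-prenylcyclohexan-1-one, via lithium enolate 12 (not isolated)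
Conditions: Me2CuLi (from CuI and MeLi), Et2O, −20 → 0 °C; then CH2O (g), −78 → −40 °C; aq. NH4Cl
Reagents that add atoms: lithium dimethylcuprate [Li+].C[Cu-]C; formaldehyde C=O
Why: Cuprate conjugate addition creates the C8 gem-dimethyl group and a regiodefined enolate, which is trapped by aldol addition to formaldehyde; attack should be axial, anti to the axial C8 methyl and trans to the equatorial C7 geranyl, which sets C1 with the hydroxymethyl group on the face opposite to that geranyl.

Step 8
Reactants: 13 (2S,4R)-4-geranyl-2-(hydroxymethyl)-3,3-dimethyl-2-prenylcyclohexan-1-one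
Product: 14 MOP ether of 13
Conditions: 2-methoxypropene, PPTS (cat.), CH2Cl2, 0 °C
Reagents that add atoms: 2-methoxypropene COC(C)=C
Why: Acid-catalysed addition of the alcohol to the enol ether gives a mixed ketal under conditions too mild for retro-aldol cleavage or alkene protonation; the ketal is base-stable, carries no stereocentre and offers two oxygens to bind lithium in step 13.

Step 9
Reactants: 14 MOP ether of 13; 7 geranyl bromide
Product: 15 C5-geranylated MOP ether (C5 epimers)
Conditions: LiN(i-Pr)2, THF, −78 °C; then 7, −78 → 0 °C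
Reagents that add atoms: none
Why: Enolate alkylation is regiospecific because C5 is the only enolisable carbon (C1 is quaternary); the C5 configuration is left uncontrolled because this centre is planarised again in step 13.

Step 10
Reactants: 16 3,4-dihydroxybenzaldehyde
Product: 17 3,4-bis(TBS-oxy)benzaldehyde
Conditions: TBSCl, imidazole, DMF, rt
Reagents that add atoms: tert-butyldimethylsilyl chloride CC(C)(C)[Si](C)(C)Cl
Why: Imidazole-promoted silylation of both phenols gives ethers that survive organolithium reagents and mild acid and are removed by base or fluoride at the end.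

Step 11
Reactants: 17 3,4-bis(TBS-oxy)benzaldehyde
Product: 18 1,1-dibromo-2-arylethene
Conditions: CBr4, PPh3, CH2Cl2, 0 °C
Reagents that add atoms: carbon tetrabromide BrC(Br)(Br)Br
Why: First stage of the Corey–Fuchs reaction, a Wittig-type olefination by the dibromomethylene ylide.

Step 12
Reactants: 18 1,1-dibromo-2-arylethene
Product: 20 3-arylprop-2-ynal, via lithium acetylide 19 (not isolated)
Conditions: n-BuLi (2.1 equiv), THF, −78 °C; then DMF, −78 → 0 °C; cold 1 M HCl
Reagents that add atoms: N,N-dimethylformamide CN(C)C=O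
Why: Second stage of the Corey–Fuchs reaction (bromine–lithium exchange and rearrangement to the acetylide) followed by formylation with DMF, whose adduct collapses to the ynal only on the acidic quench.

Step 13
Reactants: 15 C5-geranylated MOP ether (C5 epimers); 20 3-arylprop-2-ynal
Product: 22 C1-hydroxymethyl C5-(1-hydroxy-3-arylprop-2-ynyl) diol, via MOP-protected aldol adduct 21 (not isolated)
Conditions: LiN(i-Pr)2, THF, −78 → 0 °C; then 20, −78 °C; AcOH, −78 °C; then AcOH/THF/H2O, rt
Reagents that add atoms: none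
Why: Directed aldol addition of the tetrasubstituted lithium enolate to the non-enolisable ynal through a closed transition state: lithium is held on the upper face by the ketal oxygens of the axial C1 oxymethyl group and attack is axial, trans to the equatorial C7 geranyl, so the new C5–C4 bond should form cis to the C1 oxymethyl carbon (the carbinol centre is left uncontrolled because it is oxidised next), and aqueous acetic acid then cleaves the very labile mixed ketal without touching the aryl silyl ethers.

Step 14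
Reactants: 22 C1-hydroxymethyl C5-(1-hydroxy-3-arylprop-2-ynyl) diol
Product: 23 C1-formyl C5-(3-arylpropynoyl) cyclohexanone
Conditions: Dess–Martin periodinane (3 equiv), CH2Cl2, 0 °C → rt
Reagents that add atoms: none
Why: Dess–Martin oxidation converts the neopentyl primary alcohol and the propargylic alcohol to aldehyde and ynone in one operation; both new carbonyls flank quaternary carbons, so C1 and C5 cannot epimerise.

Step 15
Reactants: 23 C1-formyl C5-(3-arylpropynoyl) cyclohexanone
Product: 24 ynone (E)-aldoxime (key-step precursor)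
Conditions: NH2OH·HCl (1.05 equiv), NaOAc, EtOH/THF, 0 °C
Reagents that add atoms: hydroxylamine hydrochloride Cl.NO
Why: Oxime condensation: one equivalent of buffered hydroxylamine should condense with the aldehyde at 0 °C far faster than it attacks the hindered ketones or adds to the β-aryl ynone, and the neopentyl aldoxime should settle as the (E) isomer, which cannot cyclise onto the C9 ketone.

Step 16
Reactants: 24 ynone (E)-aldoxime (key-step precursor)
Product: 27 isoxazole-fused bicyclo[3.3.1]nonane-4,9-dione, via hydroximoyl chloride 25 (not isolated), via nitrile oxide 26 (not isolated)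
Conditions: NCS, pyridine (cat.), CHCl3, 0 °C → rt; then Et3N (slow addition), CH2Cl2 (0.005 M), rt → 40 °C
Reagents that add atoms: none
Why: N-Chlorosuccinimide chlorinates the aldoxime carbon to the hydroximoyl chloride 25, triethylamine removes HCl to give the nitrile oxide 26 on C1, and this adds in a concerted [3+2] cycloaddition across the C5 ynone, its carbon (C2) bonding to C3 and its oxygen to the aryl-bearing carbon. The closest known reaction type is the intramolecular nitrile oxide–alkyne cycloaddition that gives ring-fused isoxazoles. Ring B (C1–C2–C3–C4–C5–C9) closes through the new C2–C3 bond in the fused, 6-exo-dig sense, and the isoxazole closes as the five-membered ring of the same cycloaddition by O–C(aryl) bonding. No stereocentre is created; the cis, 1,3-diaxial placement of the two reacting arms was fixed in steps 7 and 13 and is the only arrangement from which a bicyclo[3.3.1]nonane can form. The step needs fused rather than bridged regiochemistry, which the four-atom tether C1–C9–C5–C4 enforces and the polarisation of the β-aryl ynone reinforces, and it needs the ynone to win over the five trisubstituted alkenes, which are trans to or geminal with the dipole and cannot reach it without severe strain. Dimerisation to the furoxan is held back by the tertiary, neopentyl-like environment of the nitrile oxide and by slow addition of base at high dilution.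

Step 17
Reactants: 27 isoxazole-fused bicyclo[3.3.1]nonane-4,9-dione
Product: 28 bicyclic C2-amino enedione (vinylogous amide)
Conditions: Mo(CO)6, MeCN/H2O, 80 °C
Reagents that add atoms: none
Why: Reductive cleavage of the isoxazole N–O bond by zerovalent molybdenum with water as proton source is the known route from isoxazoles to β-amino enones and should leave the isolated alkenes, the ketones and the silyl ethers untouched; no stereocentre is affected.

Step 18
Reactants: 28 bicyclic C2-amino enedione (vinylogous amide)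
Product: 30 guttiferone B, via catechol enaminone 29 (not isolated)
Conditions: LiOH, 1,4-dioxane/H2O (degassed, Ar), rt → 90 °C; then 1 M HCl, 0 °C, pH 3
Reagents that add atoms: water O
Why: Hydroxide first cleaves the two aryl silyl ethers and then hydrolyses the vinylogous amide by addition–elimination at C2 with loss of ammonia, the known alkaline hydrolysis of 2-acyl-3-aminocyclohexenones, driven by formation of the stabilised triketone enolate; base avoids the acid-induced cyclisation of the enol onto the prenyl and geranyl alkenes, and the non-enolisable bridgeheads keep all three stereocentres safe.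

Compound list

1 | cyclohexane-1,3-dione | O=C1CCCC(=O)C1 | starting material
2 | prenyl bromide (1-bromo-3-methylbut-2-ene) | CC(C)=CCBr | starting material
3 | 2-prenylcyclohexane-1,3-dione | CC(C)=CCC1C(=O)CCCC1=O | intermediate
4 | 3-methoxy-2-prenylcyclohex-2-en-1-one | COC1=C(CC=C(C)C)C(=O)CCC1 | intermediate
5 | RAMP, (R)-1-amino-2-(methoxymethyl)pyrrolidine | COC[C@H]1CCCN1N | starting material
6 | (E)-RAMP hydrazone of 4 (amino nitrogen anti to the prenyl-bearing carbon) | COC1=C(CC=C(C)C)/C(=N/N2CCC[C@@H]2COC)CCC1 | intermediate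
7 | geranyl bromide, (2E)-1-bromo-3,7-dimethylocta-2,6-diene | CC(C)=CCC/C(C)=C/CBr | starting material
8 | (E)-RAMP hydrazone of (6R)-6-geranyl-3-methoxy-2-prenylcyclohex-2-en-1-one | CC(C)=CCC/C(C)=C/C[C@H]1CCC(OC)=C(CC=C(C)C)/C1=N/N1CCC[C@@H]1COC | intermediate
9 | (6R)-6-geranyl-3-methoxy-2-prenylcyclohex-2-en-1-one | CC(C)=CCC/C(C)=C/C[C@H]1CCC(OC)=C(CC=C(C)C)C1=O | intermediate
10 | tertiary carbinol from 1,2-addition of methyl to 9 (carbinol epimers; lithium alkoxide before the acid; formed in the flask) | CC(C)=CCC/C(C)=C/C[C@H]1CCC(OC)=C(CC=C(C)C)C1(C)O | intermediate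
11 | (4R)-4-geranyl-3-methyl-2-prenylcyclohex-2-en-1-one | CC(C)=CCC/C(C)=C/C[C@H]1CCC(=O)C(CC=C(C)C)=C1C | intermediate
12 | lithium enolate (C1=C9) of (4R)-4-geranyl-3,3-dimethyl-2-prenylcyclohexanone (formed in the flask) | CC(C)=CCC/C(C)=C/C[C@H]1CCC(O[Li])=C(CC=C(C)C)C1(C)C | intermediate
13 | (2S,4R)-4-geranyl-2-(hydroxymethyl)-3,3-dimethyl-2-prenylcyclohexan-1-one (C1 hydroxymethyl trans to C7 geranyl) | CC(C)=CCC/C(C)=C/C[C@H]1CCC(=O)[C@](CC=C(C)C)(CO)C1(C)C | intermediate
14 | MOP ether of 13, (2S,4R) | CC(C)=CCC/C(C)=C/C[C@H]1CCC(=O)[C@](CC=C(C)C)(COC(C)(C)OC)C1(C)C | intermediate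
15 | C5-geranylated MOP ether: ring A ketone with C1 prenyl and CH2O-MOP, C5 H and geranyl (epimers), C7 geranyl; C1 and C7 as in 14 | CC(C)=CCC/C(C)=C/C[C@H]1CC(C/C=C(\C)CCC=C(C)C)C(=O)[C@](CC=C(C)C)(COC(C)(C)OC)C1(C)C | intermediate
16 | 3,4-dihydroxybenzaldehyde | O=Cc1ccc(O)c(O)c1 | starting material
17 | 3,4-bis(TBS-oxy)benzaldehyde | O=Cc1ccc(O[Si](C)(C)C(C)(C)C)c(O[Si](C)(C)C(C)(C)C)c1 | intermediate
18 | 1,1-dibromo-2-[3,4-bis(TBS-oxy)phenyl]ethene | BrC(Br)=Cc1ccc(O[Si](C)(C)C(C)(C)C)c(O[Si](C)(C)C(C)(C)C)c1 | intermediate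
19 | lithium [3,4-bis(TBS-oxy)phenyl]acetylide (formed in the flask) | [Li]C#Cc1ccc(O[Si](C)(C)C(C)(C)C)c(O[Si](C)(C)C(C)(C)C)c1 | intermediate
20 | 3-[3,4-bis(TBS-oxy)phenyl]prop-2-ynal | O=CC#Cc1ccc(O[Si](C)(C)C(C)(C)C)c(O[Si](C)(C)C(C)(C)C)c1 | intermediate
21 | MOP-protected aldol adduct: C5 bears geranyl and CH(OH)C≡C–Ar cis to the C1 CH2O-MOP group, both trans to the C7 geranyl; carbinol epimers; lithium alkoxide before the quench; formed in the flask | CC(C)=CCC/C(C)=C/C[C@H]1C[C@@](C(O)C#Cc2ccc(O[Si](C)(C)C(C)(C)C)c(O[Si](C)(C)C(C)(C)C)c2)(C/C=C(\C)CCC=C(C)C)C(=O)[C@](CC=C(C)C)(COC(C)(C)OC)C1(C)C | intermediate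
22 | diol: C1 prenyl and CH2OH, C5 geranyl and CH(OH)C≡C–Ar (cis to CH2OH), C7 geranyl; carbinol epimers | CC(C)=CCC/C(C)=C/C[C@H]1C[C@@](C(O)C#Cc2ccc(O[Si](C)(C)C(C)(C)C)c(O[Si](C)(C)C(C)(C)C)c2)(C/C=C(\C)CCC=C(C)C)C(=O)[C@](CC=C(C)C)(CO)C1(C)C | intermediate
23 | keto aldehyde ynone: C1 prenyl and CHO, C5 geranyl and 3-arylpropynoyl (cis to CHO), C7 geranyl | CC(C)=CCC/C(C)=C/C[C@H]1C[C@@](C(=O)C#Cc2ccc(O[Si](C)(C)C(C)(C)C)c(O[Si](C)(C)C(C)(C)C)c2)(C/C=C(\C)CCC=C(C)C)C(=O)[C@](CC=C(C)C)(C=O)C1(C)C | intermediate
24 | ynone (E)-aldoxime, key-step precursor: C1 prenyl and (E)-CH=NOH, C5 geranyl and 3-arylpropynoyl (cis to the oxime carbon), C7 geranyl trans to both | CC(C)=CCC/C(C)=C/C[C@H]1C[C@@](C(=O)C#Cc2ccc(O[Si](C)(C)C(C)(C)C)c(O[Si](C)(C)C(C)(C)C)c2)(C/C=C(\C)CCC=C(C)C)C(=O)[C@](CC=C(C)C)(/C=N/O)C1(C)C | intermediate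
25 | hydroximoyl chloride of 24 (formed in the flask) | CC(C)=CCC/C(C)=C/C[C@H]1C[C@@](C(=O)C#Cc2ccc(O[Si](C)(C)C(C)(C)C)c(O[Si](C)(C)C(C)(C)C)c2)(C/C=C(\C)CCC=C(C)C)C(=O)[C@](CC=C(C)C)(C(Cl)=NO)C1(C)C | intermediate
26 | C1 nitrile oxide (formed in the flask) | CC(C)=CCC/C(C)=C/C[C@H]1C[C@@](C(=O)C#Cc2ccc(O[Si](C)(C)C(C)(C)C)c(O[Si](C)(C)C(C)(C)C)c2)(C/C=C(\C)CCC=C(C)C)C(=O)[C@](CC=C(C)C)(C#[N+][O-])C1(C)C | intermediate
27 | isoxazole-fused bicyclo[3.3.1]nonane-4,9-dione (isoxazole nitrogen on C2, oxygen on the aryl carbon, C3 shared) | CC(C)=CCC/C(C)=C/C[C@H]1C[C@@]2(C/C=C(\C)CCC=C(C)C)C(=O)[C@](CC=C(C)C)(c3noc(-c4ccc(O[Si](C)(C)C(C)(C)C)c(O[Si](C)(C)C(C)(C)C)c4)c3C2=O)C1(C)C | intermediate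
28 | bicyclic vinylogous amide: C2 amino, C2=C3, C3 3,4-bis(TBS-oxy)benzoyl, C4 and C9 ketones | CC(C)=CCC/C(C)=C/C[C@H]1C[C@@]2(C/C=C(\C)CCC=C(C)C)C(=O)[C@](CC=C(C)C)(C(N)=C(C(=O)c3ccc(O[Si](C)(C)C(C)(C)C)c(O[Si](C)(C)C(C)(C)C)c3)C2=O)C1(C)C | intermediate
29 | catechol enaminone (28 without the silyl groups; lithium phenolate in the flask) | CC(C)=CCC/C(C)=C/C[C@H]1C[C@@]2(C/C=C(\C)CCC=C(C)C)C(=O)[C@](CC=C(C)C)(C(N)=C(C(=O)c3ccc(O)c(O)c3)C2=O)C1(C)C | intermediate
30 | guttiferone B | CC(C)=CCC/C(C)=C/C[C@H]1C[C@@]2(C/C=C(\C)CCC=C(C)C)C(=O)[C@](CC=C(C)C)(C(=O)C(C(=O)c3ccc(O)c(O)c3)=C2O)C1(C)C | target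

Total step count: 18. Longest linear sequence: 15 steps (steps 1–9 and 13–18); steps 10–12 make the ynal in a side branch.

Steps most likely to fail

1. Step 16. The nitrile oxide may dimerise, or the ynone may be consumed by addition of chloride or amine, or electrophilic chlorine may attack the trisubstituted alkenes, before ring B closes. The fallback sets out from 24 and comes back at 28, so that steps 16 and 17 are bypassed. The aldoxime is dehydrated (Burgess reagent, THF, rt) to the nitrile ynone F1. Diethylamine is added across the ynone (EtOH, rt) to give the β-diethylamino enone F2, and aqueous oxalic acid in THF hydrolyses this to the nitrile 1,3-diketone F3. LiN(SiMe3)2 in THF (0 → 50 °C) then generates the diketone enolate, whose C3 adds to the nitrile carbon C2 in a Thorpe-type cyclisation. This closes ring B by the same C2–C3 bond and gives the vinylogous amide 28 directly; the route resumes at step 18.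

2. Step 13. Deprotonation of the hindered C5–H may be slow, the ynal may attack the enolate face anti to the C1 oxymethyl group (giving the trans isomer, which cannot cyclise), or the crowded aldolate may revert on warming. The fallback sets out from 15 and comes back at 23, delivering the acyl group from the C1 arm itself. The mixed ketal of 15 is cleaved (PPTS, MeOH, 0 °C) to the C5-geranyl hydroxymethyl ketone F4. The acetylide from 18 (n-BuLi, THF, −78 °C) is carboxylated with CO2 to 3-[3,4-bis(TBS-oxy)phenyl]propiolic acid F5. Steglich esterification (DCC, cat. DMAP, CH2Cl2) joins the two as the arylpropiolate ester F6. LiN(SiMe3)2 (THF, −78 → 0 °C) then forms the C5 enolate, which attacks the tethered ester carbonyl through a six-membered transition state. This intramolecular Claisen-type O→C acyl transfer, the aliphatic counterpart of the Baker–Venkataraman shift, can place the acyl group only on the face that carries the C1 oxymethyl carbon and should give the C1-hydroxymethyl C5-ynone F7. Dess–Martin oxidation of its primary alcohol gives 23.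

3. Step 3. The hydrazine nitrogen may displace the methoxy group by addition–elimination instead of condensing at the carbonyl, and the enol ether may be lost during hydrazone cleavage in step 5; either process would cut off the supply of 9. The fallback sets out from 4 and comes back at 11, moving the auxiliary chemistry to a plain enone. Reduction of 4 (LiAlH4, Et2O, 0 °C; then 1 M HCl) gives 2-prenylcyclohex-2-en-1-one F8. Condensation with RAMP (cat. p-TsOH, benzene, reflux) gives the hydrazone F9. LiN(i-Pr)2 and then geranyl bromide (THF, −100 → −78 °C) alkylate the CH2 next to C=N with the same topicity to give the alkylated hydrazone F10. Aqueous oxalic acid releases (6R)-6-geranyl-2-prenylcyclohex-2-en-1-one F11. MeLi/CeCl3 (THF, −78 °C) adds 1,2 to give the tertiary allylic alcohol F12, and oxidative 1,3-transposition with [C5H5NH][CrO3Cl] (CH2Cl2, rt) delivers enone 11.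

Further compounds

F1 | step 16 | nitrile ynone (C1 cyano in place of the aldoxime of 24) | CC(C)=CCC/C(C)=C/C[C@H]1C[C@@](C(=O)C#Cc2ccc(O[Si](C)(C)C(C)(C)C)c(O[Si](C)(C)C(C)(C)C)c2)(C/C=C(\C)CCC=C(C)C)C(=O)[C@](CC=C(C)C)(C#N)C1(C)C
F2 | step 16 | β-diethylamino enone from F1 (alkene geometry not fixed) | CC(C)=CCC/C(C)=C/C[C@H]1C[C@@](C(=O)C=C(N(CC)CC)c2ccc(O[Si](C)(C)C(C)(C)C)c(O[Si](C)(C)C(C)(C)C)c2)(C/C=C(\C)CCC=C(C)C)C(=O)[C@](CC=C(C)C)(C#N)C1(C)C
F3 | step 16 | nitrile 1,3-diketone (C5 3-aryl-3-oxopropanoyl, C1 cyano) | CC(C)=CCC/C(C)=C/C[C@H]1C[C@@](C(=O)CC(=O)c2ccc(O[Si](C)(C)C(C)(C)C)c(O[Si](C)(C)C(C)(C)C)c2)(C/C=C(\C)CCC=C(C)C)C(=O)[C@](CC=C(C)C)(C#N)C1(C)C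
F4 | step 13 | C5-geranyl hydroxymethyl ketone (15 without the MOP group; C5 epimers) | CC(C)=CCC/C(C)=C/C[C@H]1CC(C/C=C(\C)CCC=C(C)C)C(=O)[C@](CC=C(C)C)(CO)C1(C)C
F5 | step 13 | 3-[3,4-bis(TBS-oxy)phenyl]propiolic acid | OC(=O)C#Cc1ccc(O[Si](C)(C)C(C)(C)C)c(O[Si](C)(C)C(C)(C)C)c1
F6 | step 13 | arylpropiolate ester of F4 | CC(C)=CCC/C(C)=C/C[C@H]1CC(C/C=C(\C)CCC=C(C)C)C(=O)[C@](CC=C(C)C)(COC(=O)C#Cc2ccc(O[Si](C)(C)C(C)(C)C)c(O[Si](C)(C)C(C)(C)C)c2)C1(C)C
F7 | step 13 | C1-hydroxymethyl C5-(3-arylpropynoyl) ketone (acyl cis to CH2OH) | CC(C)=CCC/C(C)=C/C[C@H]1C[C@@](C(=O)C#Cc2ccc(O[Si](C)(C)C(C)(C)C)c(O[Si](C)(C)C(C)(C)C)c2)(C/C=C(\C)CCC=C(C)C)C(=O)[C@](CC=C(C)C)(CO)C1(C)C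
F8 | step 3 | 2-prenylcyclohex-2-en-1-one | CC(C)=CCC1=CCCCC1=O
F9 | step 3 | (E)-RAMP hydrazone of F8 | CC(C)=CCC1=CCCC/C1=N\N1CCC[C@@H]1COC
F10 | step 3 | (E)-RAMP hydrazone of (6R)-6-geranyl-2-prenylcyclohex-2-en-1-one | CC(C)=CCC/C(C)=C/C[C@H]1CCC=C(CC=C(C)C)/C1=N/N1CCC[C@@H]1COC
F11 | step 3 | (6R)-6-geranyl-2-prenylcyclohex-2-en-1-one | CC(C)=CCC/C(C)=C/C[C@H]1CCC=C(CC=C(C)C)C1=O
F12 | step 3 | (6R)-6-geranyl-1-methyl-2-prenylcyclohex-2-en-1-ol (carbinol epimers) | CC(C)=CCC/C(C)=C/C[C@H]1CCC=C(CC=C(C)C)C1(C)O
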